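**Plan**

- Cuts: first the O1–C2 bond of the pyranone, back to an ortho-hydroxyaryl β-methoxy enone; then the C4–C4a bond between the carbonyl carbon and ring A, back to 2-methoxy-1,4-benzoquinone and a β-methoxy enal carrying C2, C3, C4 and ring B; then both formyl carbons from the benzylic carbon of 3,4,5-trimethoxyphenylacetic acid.
- Enabling feature: in ring A the pyranone oxygen on C8a and the hydroxyl on C6 are para to each other, so ring A is a hydroquinone. With the methoxy on C7 it is 2-methoxy-1,4-benzoquinone at the reduced level, and C4a is the quinone carbon para to that methoxy (quinone C5), its best acceptor position.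
- Forward: ring B is bought. Its benzylic carbon (C3) is formylated twice (C2 and C4 from DMF, carboxyl lost as CO2) and the enol is methylated. Ring A arrives as the quinone and re-aromatises in the light-driven C4–C4a acylation. Ring C closes last by O1–C2 addition–elimination with loss of methanol, leaving the C6 hydroxyl free without any protecting group.
- Stereochemistry: the target has no stereocentre; the only stereo-element on the way, the enol ether double bond, is erased at the ring closure.

Key step: step 5

Assumption: the push-pull double bonds of the vinamidinium, enaminone, enolate, enol ether and aroyl enol ether intermediates are written as E for definiteness; they equilibrate readily and either geometry leads to the same chromone.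

**Route**

Step 1
Reactants: 1 3,4,5-trimethoxyphenylacetic acid; 2 N,N-dimethylformamide (reactant and solvent)
Product: 4 (E)-3-(dimethylamino)-2-(3,4,5-trimethoxyphenyl)acrolein, via vinamidinium chloride 3 (not isolated)
Conditions: POCl3 (3 equiv), DMF, 0 °C then 80 °C (CO2 evolution); ice, aq K2CO3 to pH 9–10, 50 °C
Reagents that add atoms: water, O (aldehyde oxygen, introduced at the hydrolysis)
Why: Vilsmeier–Arnold decarboxylative double formylation of an arylacetic acid, in which the activated benzylic carbon is aminomethylenated twice with loss of CO2 to the vinamidinium salt 3 (whose cationic side chain shields the trimethoxyphenyl ring from ring formylation), and mild carbonate hydrolysis stops at the vinylogous formamide 4.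

Step 2
Reactants: 4 (E)-3-(dimethylamino)-2-(3,4,5-trimethoxyphenyl)acrolein
Product: 6 2-(3,4,5-trimethoxyphenyl)malondialdehyde, via sodium enolate 5 (not isolated)
Conditions: 2 M aq NaOH, EtOH, reflux; then 2 M HCl to pH 2, 0 °C
Reagents that add atoms: sodium hydroxide, [Na+].[OH-]
Why: Saponification of a vinylogous amide, in which hydroxide adds to the β-carbon and expels dimethylamine to give the stabilised enolate 5, and acidification precipitates the dialdehyde as its hydroxymethylene enol.

Step 3
Reactants: 6 2-(3,4,5-trimethoxyphenyl)malondialdehyde
Product: 7 (E)-3-methoxy-2-(3,4,5-trimethoxyphenyl)acrolein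
Conditions: Me2SO4 (1.1 equiv), K2CO3, acetone, rt; neutral, non-aqueous-acid work-up
Reagents that add atoms: dimethyl sulfate, COS(=O)(=O)OC
Why: O-alkylation of a vinylogous carboxylate (Williamson-type methylation of a β-dicarbonyl enolate by a hard electrophile), favoured over C-methylation because the latter would build a quaternary benzylic carbon bearing two formyl groups.

Step 4
Reactants: 8 2-methoxyhydroquinone
Product: 9 2-methoxy-1,4-benzoquinone
Conditions: Ag2O (1.5 equiv), MgSO4, Et2O, rt, dark; filter, recrystallise, use fresh
Reagents that add atoms: none
Why: Two-electron oxidation of an electron-rich hydroquinone to the quinone by Ag2O under neutral anhydrous conditions, the classical quinone preparation, which leaves the methyl ether untouched.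

Step 5
Reactants: 7 (E)-3-methoxy-2-(3,4,5-trimethoxyphenyl)acrolein; 9 2-methoxy-1,4-benzoquinone
Product: 10 (E)-1-(2,5-dihydroxy-4-methoxyphenyl)-3-methoxy-2-(3,4,5-trimethoxyphenyl)prop-2-en-1-one
Conditions: hν (blue LEDs, 420–450 nm), 9 (1.5 equiv, in portions), degassed PhH, Ar, rt
Reagents that add atoms: none
Why: Proposed new method: light above 400 nm is absorbed only by quinone 9, whose n,π* triplet abstracts the formyl hydrogen of 7; the semiquinone and acyl radicals then combine at quinone C5 (or the acyl radical adds there in a short chain, any O-acyl product being corrected by a photo-Fries shift), and enolisation of the acyl enedione gives hydroquinone 10, so the C4–C4a bond forms while ring A is reduced, with no co-product. The closest known reaction type is the photochemical Friedel–Crafts-type acylation of 1,4-quinones by aldehydes, which tolerates simple enals; a β-methoxy α-aryl enal and a methoxyquinone are untested there, and the unsaturated acyl radical is used because it cannot lose CO as the acyl radical of an arylacetaldehyde would. No ring closes and no stereocentre is created in this step, the pyranone closing only in step 6. The selectivity needed is C-acylation at C5 and not at C6 or C3: the methoxy group makes the C4 carbonyl a vinylogous ester, so C5, β to the unperturbed C1 carbonyl and unhindered, is the acceptor carbon for a nucleophilic acyl radical and the open ortho position of the semiquinone formed by abstraction at O1. Hydrogen abstraction must also outrun electron-transfer quenching by the trimethoxyphenyl ring and [2+2] addition to the enol ether, which benzene (poor at supporting charge separation), long-wavelength light and the electron-poor push-pull character of that double bond should favour. The regiochemistry would be checked on 10 by 1H NMR, two para singlets being expected for ring A against meta-coupled doublets for the C6-acylated isomer.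

Step 6
Reactants: 10 (E)-1-(2,5-dihydroxy-4-methoxyphenyl)-3-methoxy-2-(3,4,5-trimethoxyphenyl)prop-2-en-1-one
Product: 11 6-hydroxy-7-methoxy-3-(3,4,5-trimethoxyphenyl)chromen-4-one
Conditions: TsOH·H2O (10 mol %), MeOH, 50 °C, Ar
Reagents that add atoms: none
Why: 6-endo oxa-Michael addition of the ketone-chelated ortho hydroxyl to the β-methoxy enone followed by acid-catalysed loss of methanol (the usual addition–elimination closure of isoflavones from 2-hydroxyaryl β-heteroatom enones), while the other hydroquinone hydroxyl is meta to the acyl group, cannot reach C2 and so remains as the free C6 phenol.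

**Compound list**

1 | 3,4,5-trimethoxyphenylacetic acid | COc1cc(CC(=O)O)cc(OC)c1OC | starting material
2 | N,N-dimethylformamide | CN(C)C=O | starting material
3 | 2-(3,4,5-trimethoxyphenyl)-1,3-bis(dimethylamino)trimethinium chloride (vinamidinium salt, written as the chloride) | CN(C)/C=C(/C=[N+](C)C)c1cc(OC)c(OC)c(OC)c1.[Cl-] | intermediate
4 | (E)-3-(dimethylamino)-2-(3,4,5-trimethoxyphenyl)acrolein | CN(C)/C=C(/C=O)c1cc(OC)c(OC)c(OC)c1 | intermediate
5 | sodium (E)-3-oxo-2-(3,4,5-trimethoxyphenyl)prop-1-en-1-olate | [Na+].[O-]/C=C(/C=O)c1cc(OC)c(OC)c(OC)c1 | intermediate
6 | 2-(3,4,5-trimethoxyphenyl)malondialdehyde (present as the hydroxymethylene enol) | O=CC(C=O)c1cc(OC)c(OC)c(OC)c1 | intermediate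
7 | (E)-3-methoxy-2-(3,4,5-trimethoxyphenyl)acrolein | CO/C=C(/C=O)c1cc(OC)c(OC)c(OC)c1 | intermediate
8 | 2-methoxyhydroquinone (2-methoxybenzene-1,4-diol) | COc1cc(O)ccc1O | starting material
9 | 2-methoxy-1,4-benzoquinone | COC1=CC(=O)C=CC1=O | intermediate
10 | (E)-1-(2,5-dihydroxy-4-methoxyphenyl)-3-methoxy-2-(3,4,5-trimethoxyphenyl)prop-2-en-1-one | CO/C=C(/C(=O)c1cc(O)c(OC)cc1O)c1cc(OC)c(OC)c(OC)c1 | intermediate
11 | 6-hydroxy-7-methoxy-3-(3,4,5-trimethoxyphenyl)chromen-4-one | COc1cc2occ(-c3cc(OC)c(OC)c(OC)c3)c(=O)c2cc1O | target

**Count**

Total steps: 6. Longest linear sequence: 5 steps (steps 1, 2, 3, 5, 6); step 4 is the one-step side branch to the quinone.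

**Steps most likely to fail**

Step 5 (the proposed new method). The excited quinone may be quenched unproductively by electron transfer from the trimethoxyphenyl ring, may add [2+2] to the enol ether, or the acyl group may be delivered to the wrong quinone carbon. Adventitious oxidation to the acylquinone is the minor problem and would be reversed by a wash with aqueous Na2S2O4. The fallback uses known polar chemistry; it sets out from hydroquinone 8 and acid 1 and comes back at target 11. Hydroquinone 8 is C-acylated by acid 1 in neat BF3·OEt2 at 80–90 °C (Friedel–Crafts acylation at the position para to the methoxy and ortho to a hydroxyl) to give the deoxybenzoin 1-(2,5-dihydroxy-4-methoxyphenyl)-2-(3,4,5-trimethoxyphenyl)ethanone F1. F1 is then treated with DMF, BF3·OEt2 and MsCl at 70–90 °C, which aminomethylenates the active methylene and closes the pyranone in the same pot to 11. This one-carbon insertion tolerates free, non-chelated phenols. The same C4–C4a and O1–C2 bonds are made, but without the redox-neutral quinone coupling.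

Step 3. The ambident enolate may be methylated on carbon, or the vinylogous ester may be hydrolysed back to 6 during work-up. The fallback sets out from 6 and comes back at 7. SOCl2 in CH2Cl2 converts the vinylogous acid into the vinylogous acid chloride (E)-3-chloro-2-(3,4,5-trimethoxyphenyl)acrolein F2. NaOMe in MeOH at 0 °C then replaces chloride by addition–elimination at the β-carbon. The oxygen–carbon bond is thus made at the vinylic carbon by the nucleophile, and C-alkylation is excluded by design.

Step 1. The electrophilic medium may formylate the activated trimethoxyphenyl ring, or decarboxylation may stall at a mono-formylated stage. The fallback sets out from 1 and comes back at 4. BH3·SMe2 in THF reduces the acid to 2-(3,4,5-trimethoxyphenyl)ethanol F3. Dess–Martin periodinane in CH2Cl2 gives (3,4,5-trimethoxyphenyl)acetaldehyde F4, used at once. Condensation with DMF dimethyl acetal in toluene at 80 °C gives 4. The arene never meets an electrophilic formylating agent, and the former carboxyl carbon is kept as the formyl carbon instead of being lost.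

**Further compounds**

F1 | step 5 | 1-(2,5-dihydroxy-4-methoxyphenyl)-2-(3,4,5-trimethoxyphenyl)ethanone | COc1cc(O)c(C(=O)Cc2cc(OC)c(OC)c(OC)c2)cc1O
F2 | step 3 | (E)-3-chloro-2-(3,4,5-trimethoxyphenyl)acrolein | Cl/C=C(/C=O)c1cc(OC)c(OC)c(OC)c1
F3 | step 1 | 2-(3,4,5-trimethoxyphenyl)ethanol | COc1cc(CCO)cc(OC)c1OC
F4 | step 1 | (3,4,5-trimethoxyphenyl)acetaldehyde | COc1cc(CC=O)cc(OC)c1OC
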